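The numbers in the tables were computed from invented constants; noise was put on by code.

Follow one molecule of target through the flask and ask, at each moment, what its chance of surviving is.

| setting | green | red | amber | beta | delta | theta |
|---|---|---|---|---|---|---|
| substrate | 0.050 M | 0.050 M | 0.050 M | 0.050 M | 0.050 M | 0.050 M |
| coupling partner | 0.35 equiv | 1.3 equiv | 3.8 equiv | 0.400 equiv | 1.20 equiv | 4.00 equiv |
| initiator | 10 mol% | 10 mol% | 10 mol% | 10 mol% | 10 mol% | 10 mol% |
| remark | run made earlier | run made earlier | run made earlier |  |  |  |
| time |  |  |  | 4.0 min | 4.0 min | 4.0 min |

| run | time / s | target / % | substrate / % |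
|---|---|---|---|
| green | 10.0 | 18 | 73 |
| green | 20.0 | 25 | 67 |
| green | 30.0 | 21 | 59 |
| green | 60.0 | 27 | 53 |
| green | 120 | 28 | 51 |
| red | 10.0 | 38 | 56 |
| red | 20.0 | 45 | 40 |
| red | 30.0 | 51 | 33 |
| red | 60.0 | 49 | 22 |
| red | 120 | 48 | 21 |
| amber | 25.0 | 63 | 14 |
| amber | 50.0 | 53 | 3 |
| amber | 80.0 | 41 | 0 |
| amber | 90.0 | 35 | 3 |
| amber | 120 | 31 | 1 |

(scatter of a reading: 1.5 percentage points)

- "hardly changes" means that all values lie within two and a half points (for a concentration: within two and a half percent of the largest)

- [target] at the end for beta, delta, theta, in this order
- how that number moves from the first to the last of them (falls all the way / rises, then falls / hardly changes / rises all the way / falls, then rises)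

**Bench rule.** Flat readings are usually taken as the end of a reaction, and the last of them as the yield. Green holds 27% and 28% of target, and red holds 49% and 48%, so the rule reads a level in each. Scaled by the coupling partner charged, green gives c(target) = 0.0160 M for beta.

**Its border.** Amber breaks the rule. With substrate down to 3% at 50.0 s, target still falls from 53% to 31% at 120 s, a half-life read as 90.5 s. With 3.8 equiv of coupling partner charged, this decay is taken as pseudo-first-order, its rate assumed proportional to c(coupling partner). Survival then depends on one product, c(coupling partner) times time. Taking c(coupling partner) as charge minus substrate lost gives an estimate of 0.141 M in amber, so 12.7 M·s is read as the halving dose, the product of c(coupling partner) and time over which target halves.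

**The reckoning.** The wait beyond the last readings is 120 s. The same subtraction, with red's last substrate reading taken over for delta and amber's for theta, gives 0.0205 M for delta and 0.151 M for theta. The wait then carries 0.194 halving doses in delta and 1.42 in theta. Starting from red's and amber's last readings, c(target) comes to 0.0210 M for delta and 0.00579 M for theta.

**The forecast.** It gives 0.0155 M, 0.023 M and 0.008 M, so the row rises, then falls, and for theta it says “decay continues, though perhaps slowing”. Its delta and theta values stand higher than the reckoning above.

**The result.** The flasks give 0.0151 M, 0.0205 M and 0.00528 M, and the row rises, then falls.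

    initiator → 2 initiating radical (k = 0.0430 s⁻¹)
    substrate + initiating radical → capped initiator + first chain carrier (k = 1.10 × 10⁶ M⁻¹ s⁻¹)
    coupling partner + first chain carrier ⇌ target + second chain carrier (K = 0.120, k = 3.30 × 10⁵ M⁻¹ s⁻¹)
    substrate + second chain carrier → released group + first chain carrier (k = 57000 M⁻¹ s⁻¹)
    2 first chain carrier → ended chains (k = 6.30 × 10⁷ M⁻¹ s⁻¹)
    coupling partner + target → over-reaction product (k = 0.0640 M⁻¹ s⁻¹)

**Two flasks.** In delta the chain steps ran while initiator lasted: with initiator at 0.574% of its charge at 2.00 min, substrate stood at 21.4%, and at 20.4% at 4.00 min, while coupling partner went from 42.1% to 34.8% of its charge; that dose, 2.77 M·s, takes target from 47.9% to 41.2%, and delta holds 40.9%. In theta substrate stood at 0% at 2.00 min, over-reaction ran on with coupling partner going from 66.7% to 62.3% of its charge, and that dose, 15.5 M·s, takes target from 28.3% to 12.1%, where theta holds 10.6%.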